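(All runs come from a simulation with constants of no real substance; noise was put on by code.)

How long should this flask stir to hold the most target, and how much target is that?

* the moment within 1.0 h at which there is most target
* the amount of target, in percent of the starting material charged, at that time

| setting | grey | green | ochre | flask |
|---|---|---|---|---|
| starting material | 10 mM | 10 mM | 5 mM | 10 mM |
| reagent | 0.60 equiv | 0.60 equiv | 0.60 equiv | 0.600 equiv |
| free catalyst | 1.4 mol% | 2.2 mol% | 1 mol% | 1 mol% |
| remark | run made earlier | run made earlier | run made earlier |  |
| time |  |  |  | 1.0 h |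

| run | time / min | target / % | starting material / % |
|---|---|---|---|
| grey | 1.33 | 37.9 | 58.3 |
| grey | 3.00 | 46.5 | 47.4 |
| grey | 6.00 | 41.3 | 42.4 |
| grey | 15.0 | 25.2 | 40.8 |
| grey | 40.0 | 17.8 | 40.9 |
| green | 1.33 | 43.5 | 51.2 |
| green | 3.00 | 44.2 | 45.5 |
| green | 6.00 | 32.3 | 39.8 |
| green | 15.0 | 20.2 | 39.4 |
| green | 40.0 | 18.5 | 40.0 |
| ochre | 1.33 | 20.4 | 78.6 |
| ochre | 3.00 | 37.8 | 61.2 |
| ochre | 6.00 | 45.6 | 48.6 |
| ochre | 15.0 | 42.5 | 42.0 |
| ochre | 40.0 | 23.9 | 42.0 |

(scatter of a reading: 1 percentage point)



Two chemists read these runs. Both see starting material level off near 40.9% of its charge, so reagent is the limiting reagent. Both see target rise, peak and sag towards about 18.5% of the charge. They part over the clock.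

The first chemist holds that the loading sets the clock. Ochre has the flask's 1 mol%, so she expects the flask to repeat ochre, whose top reading is 45.6% at 0.1 h.

The second chemist holds that the absolute amount of catalyst sets it. Grey's top reading, 46.5%, stands at 0.420 mM·min of catalyst dose, meaning the catalyst concentration times the time. Her evidence is late in the runs. Grey at 15.0 min and ochre at 40.0 min have doses of 2.10 mM·min and 2.00 mM·min, and they read 25.2% and 23.9%. The flask has 0.100 mM of catalyst, so grey's dose arrives at 0.0700 h, earlier than the first chemist's time.

The forecast takes the second side, but it reads the three runs together: plotting target against dose “puts all three runs on one curve”. It gives 46.3% at 0.072 h, a little later than her reckoning from grey's one reading.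

    target + free catalyst ⇌ isomer of the product + free catalyst, rate k1*[free catalyst]*[target] forward; the back reaction follows from the equilibrium constant (K = 2.20, k = 1950 M⁻¹ min⁻¹)
    reagent + free catalyst → catalyst intermediate A (k = 18200 M⁻¹ min⁻¹)
    catalyst intermediate A ⇌ by-product + catalyst intermediate B (K = 0.0197 M, k = 263 min⁻¹)
    catalyst intermediate C ⇌ free catalyst + target (K = 0.00589 M, k = 638 min⁻¹)
    starting material + catalyst intermediate B ⇌ catalyst intermediate C (K = 141 M⁻¹, k = 11800 M⁻¹ min⁻¹)

The flask peaks at 0.0796 h with 45.8% target, nearer the second chemist's time than the first's, at a dose of 0.478 mM·min. The first view keeps the height: at this loading, the neighbours charged with 25 mM and 2.5 mM reach 45.7% and 45.8%. The 2.5 mM neighbour reaches a dose of 1.50 mM·min at 1.0 h and holds 26.6% target, between green's 32.3% at 1.32 mM·min and ochre's 23.9% at 2.00 mM·min. In the flask at 1.00 h, the relaxation half-life of target and isomer of the product by the step between them alone, both ways together, is 0.0831 h, short against the 1.0 h allowed. At 1.00 h the flask holds 18.6% target beside 40.9% isomer of the product.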